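**Remark (assumptions).** Atom numbering used throughout: C1 is the ring carbon bearing OH and the exocyclic C7H2–OBz; C2 and C3 carry the acetates; C4=C5 is the ring alkene; C6 is the secondary carbinol. The SMILES is read as C1–OH, C2–OAc and C6–OH on one face and C3–OAc on the other, i.e. [(1S,2S,5S,6R)-5,6-diacetoxy-1,2-dihydroxycyclohex-3-en-1-yl]methyl benzoate. The dehydrogenase-deficient strain Ralstonia eutropha B9 is taken to be obtainable from a culture collection.

**Route in one sentence:** dioxygenase-catalysed ipso,ortho cis-dihydroxylation of benzoic acid.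

## Structural features

- The target has one carbocycle, a cyclohex-4-ene, whose exocyclic carbon C7 is joined to the ring at C1 and carries the only aromatic ring as a benzoate.
- Four contiguous stereocentres C6–C1–C2–C3 lie on one side of the C4=C5 alkene. C1 is a fully substituted carbinol; C1–OH, C2–OAc and C6–OH are mutually cis; C3–OAc is trans to C2–OAc.
- Five oxygens sit on seven carbons in three different states: two acetates (C2, C3), one primary benzoate (C7) and two free hydroxyls (tertiary C1, allylic C6).
- The compound is fragile. Base would cause acyl migration between neighbouring oxygens. Acid or heat would cause allylic ionisation and twofold elimination to an arene. The end-game must therefore be close to neutral.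
- The real difficulty is twofold: the absolute configuration of the tetrasubstituted C1 together with its oxygenated neighbours, and the trans-1,4 relation of C3–O and C6–O across the alkene with different acylation at the two ends.
- The feature exploited by the key step: the ring carbons plus C7 are the carbon skeleton of benzoic acid, and the cis C1(OH)(C7)–C2(O) unit is the ipso,ortho cis-dihydrodiol of that arene. The key step dearomatises the benzene ring across the carboxyl-bearing carbon and the adjacent CH.

## Logic of the disconnections

**12 to 9.** The C6–O bond is cut, the alkene is moved back from C4=C5 to C5=C6 and a C4–Se bond is restored (retro [2,3]-sigmatropic shift). This cut is chosen because the trans-1,4 relation of C3–O and C6–O is the hardest relative relationship, and a suprafacial shift copies the configuration of C4 onto C6. It also frees the C6 hydroxyl last, so it is the only secondary oxygen that is never acylated. The forward step must oxidise selenium chemoselectively and rearrange faster than it eliminates.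

**9 to 8.** The two acetyl–oxygen bonds at O2 and O3 are cut. This removes all base-labile groups except the benzoate from the earlier intermediates. The forward acetylation must leave the tertiary C1 hydroxyl untouched.

**8 to 7.** The C1 and C2 hydroxyls are tied back into an isopropylidene ketal. The ketal is wanted earlier as a rigid face-blocking group. The forward hydrolysis must not disturb the allylic selenide or the benzoate.

**7 to 6.** The C4–Se bond is cut, giving back a C3–C4 epoxide. One ring opening then sets C4 (the relay centre for C6) with inversion and leaves C3–O as it was made. The forward step needs attack at the allylic carbon C4 and not at C3 or C6.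

**6 to 5.** The two epoxide C–O bonds at C3 and C4 are cut to reveal a cyclohexa-3,5-diene. The gain is that the C3 and C6 oxygens both derive from one diene. The forward epoxidation must choose C3=C4 over C5=C6 and the face anti to the ketal.

**5 to 3 (via 4).** The benzoyl–O7 bond is cut and C7 is raised to the carboxylic acid level. C7 is then the carboxyl carbon of the starting arene. The forward steps are a hydride reduction and an acylation on a substrate with no other free hydroxyl.

**3 to 1 (via 2).** The ketal is removed and the C1–O and C2–O bonds are cut together, which returns the flat, achiral, seven-carbon arene 1. The enzyme product of known (1S,2R) configuration maps onto C1 and C2 of 12. It does not map onto C1 and C6, which would require the antipode, so C6–O is deliberately left to the relay chemistry. The forward step needs an enzyme that attacks ipso,ortho, on one enantiotopic face, without rearomatising.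

## Other disconnections considered

**Alternative 1:** (the first that comes to mind) cuts C1–O and C2–O as a chemical syn-dihydroxylation. The forward step is osmium tetroxide OsO4 (catalytic, N-methylmorpholine N-oxide) on the C1=C2 bond of the trans-3,6-dioxygenated diene A1, giving diol A2, then C2 acetylation and desilylation.
- A1 has allylic oxygens on both sides of C1=C2 and on opposite faces (C3–OAc and C6–OSi). The preference of OsO4 to add anti to an allylic oxygen therefore points both ways, and the face needed is syn to the bulky C6 substituent.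
- A1 is a doubly allylic 1,4-diene that can aromatise by 1,4-elimination.
- Making A1 as a single enantiomer is a problem almost as large as the target.
- The chosen plan sets C1/C2 in absolute terms before any other stereocentre exists.

**Alternative 2:** cuts C4=C5 by ring-closing metathesis. The forward step is closure of the open-chain 1,7-diene A3 with the second-generation Grubbs catalyst.
- The ring closure itself is unproblematic.
- It moves all four contiguous centres, including the tertiary carbinol, into an acyclic chain. That chain would have to be built from a sugar-derived ketone by a vinyl-metal addition of uncertain facial control.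
- Differentiated acyl groups on an acyclic polyol migrate easily.
- A dozen or more steps are foreseeable, against nine here.

**Alternative 3:** cuts the C1–O bond by oxidative dearomatisation of a phenol. The forward step is Adler–Becker oxidation of 2-hydroxybenzyl alcohol with NaIO4 to the spiro-epoxydienone A4, followed by C6 carbonyl reduction, epoxide opening at C7 by benzoate and oxidation of the diene.
- The C1 spiro centre is formed with no handle for absolute control, so A4 is racemic and a resolution is needed.
- Dienones of this type dimerise readily by Diels–Alder reaction.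
- The C2/C3 trans-dioxygenation still has to be placed regioselectively on a 2,4-dienone.
- The enzymatic dearomatisation gives the same gain in simplicity with the absolute configuration included.

Key step: step 1

## Route

Step 1
Reactants: 1 benzoic acid
Product: 2 (1S,2R)-1,2-dihydroxycyclohexa-3,5-diene-1-carboxylic acid
Conditions: whole cells of Ralstonia eutropha B9 (benzoate 1,2-dioxygenase, diol-dehydrogenase-deficient), fructose, mineral salts medium, phosphate buffer pH 7.2, air, 30 °C, fed-batch addition of 1; cell removal, acidification to pH 3 at 0 °C, EtOAc extraction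
Reagents that add atoms: dioxygen, O=O
Why: Benzoate 1,2-dioxygenase is a Rieske-type non-heme iron dioxygenase in which electrons from NADH pass through a flavin and iron–sulfur clusters to a mononuclear iron centre (divalent iron in the resting enzyme) that binds O2 next to the substrate. The activated iron–peroxo unit transfers both oxygen atoms to the adjacent ring carbons C1 and C2 from the same face, so the diol is necessarily cis; the closest known reaction type is the microbial arene cis-dihydroxylation, which is established for benzoate itself. No ring is closed: the benzene ring is dearomatised to a cyclohexa-3,5-diene that already holds all seven core carbons. C1 and C2 are created together, their cis relation by suprafacial delivery from one metal-bound O2 and their absolute (1S,2R) configuration by the enzyme pocket. The selectivity needed is ipso,ortho instead of ortho,meta attack on a single enantiotopic face, and it is secured by the carboxylate of 1, the recognition handle that holds the carboxyl-bearing carbon and one ortho carbon over the iron. The B9 mutant lacks the dehydrogenase that would decarboxylate and rearomatise 2, so 2 should accumulate in the medium while fructose metabolism keeps the NADH pool reduced. The (1S,2R) configuration is the one required at C1 and C2 of 12, and the remaining diene is the handle for C3 and C6.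

Step 2
Reactants: 2 (1S,2R)-1,2-dihydroxycyclohexa-3,5-diene-1-carboxylic acid
Product: 3 (3aS,7aR)-2,2-dimethyl-3a,7a-dihydro-1,3-benzodioxole-3a-carboxylic acid
Conditions: 2,2-dimethoxypropane (5 equiv), p-TsOH·H2O (2 mol %), acetone, 0 °C to rt; Et3N quench
Reagents that add atoms: 2,2-dimethoxypropane, COC(C)(C)OC
Why: Acid-catalysed transketalisation of the cis-1,2-diol gives the cis-fused dioxolane; anhydrous conditions at low temperature should outpace acid-promoted dehydration of the dienediol, and neither stereocentre is touched (C1 has no hydrogen, C2 keeps its C–O bond).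

Step 3
Reactants: 3 (3aS,7aR)-2,2-dimethyl-3a,7a-dihydro-1,3-benzodioxole-3a-carboxylic acid
Product: 4 [(3aR,7aR)-2,2-dimethyl-3a,7a-dihydro-1,3-benzodioxol-3a-yl]methanol
Conditions: LiAlH4 (2.5 equiv), THF, 0 °C to rt; H2O, 15% aq NaOH, H2O work-up
Reagents that add atoms: none
Why: Hydride reduction of the carboxylic acid through its lithium carboxylate and acyl aluminate; the unconjugated diene and the ketal are inert to hydride and C1 cannot epimerise (its descriptor changes from S to R only because CH2OH ranks lower than CO2H).

Step 4
Reactants: 4 [(3aR,7aR)-2,2-dimethyl-3a,7a-dihydro-1,3-benzodioxol-3a-yl]methanol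
Product: 5 [(3aR,7aR)-2,2-dimethyl-3a,7a-dihydro-1,3-benzodioxol-3a-yl]methyl benzoate
Conditions: BzCl (1.2 equiv), pyridine, DMAP (5 mol %), CH2Cl2, 0 °C to rt
Reagents that add atoms: benzoyl chloride, O=C(Cl)c1ccccc1
Why: DMAP-catalysed acylation (via the N-benzoylpyridinium ion) of the only free hydroxyl installs the C7 benzoate of the target before any acetate is present.

Step 5
Reactants: 5 [(3aR,7aR)-2,2-dimethyl-3a,7a-dihydro-1,3-benzodioxol-3a-yl]methyl benzoate
Product: 6 [(1R,2R,3S,4S)-3,4-epoxy-1,2-(isopropylidenedioxy)cyclohex-5-en-1-yl]methyl benzoate (epoxide anti to the ketal)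
Conditions: dimethyldioxirane (ca. 0.07 M in acetone, 1.2 equiv), CH2Cl2, −20 to 0 °C
Reagents that add atoms: dimethyldioxirane, CC1(C)OO1
Why: Concerted oxygen-atom transfer from the dioxirane (spiro transition state) to the more accessible alkene: the reagent should approach the convex face anti to the cis-fused dioxolane, where C3=C4 is flanked only by H-2 while C5=C6 is screened by the angular CH2OBz on C1, so both new C–O bonds (C3, C4) form on the face opposite to the C1/C2 oxygens. The neutral medium spares the vinyl epoxide, which is also less nucleophilic than the diene.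

Step 6
Reactants: 6 [(1R,2R,3S,4S)-3,4-epoxy-1,2-(isopropylidenedioxy)cyclohex-5-en-1-yl]methyl benzoate
Product: 7 [(1R,2R,3R,4R)-3-hydroxy-1,2-(isopropylidenedioxy)-4-(phenylselanyl)cyclohex-5-en-1-yl]methyl benzoate
Conditions: PhSeSePh (0.6 equiv), NaBH4 (1.3 equiv), EtOH, 0 °C; then 6 in THF, 0 °C to rt
Reagents that add atoms: diphenyl diselenide, c1ccc(cc1)[Se][Se]c1ccccc1
Why: SN2 opening of the vinyl epoxide by the soft, weakly basic benzeneselenolate (as its borate complex) at the allylic carbon C4, anti to the breaking C–O bond (trans-diaxial, Fürst–Plattner), so C4 is inverted and selenium ends on the face of the C1/C2 oxygens while C3 keeps its oxygen on the other face. Attack at C3 is disfavoured by the adjacent C2–O bond and the dioxolane, and the benzoate should survive the non-basic medium.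

Step 7
Reactants: 7 [(1R,2R,3R,4R)-3-hydroxy-1,2-(isopropylidenedioxy)-4-(phenylselanyl)cyclohex-5-en-1-yl]methyl benzoate
Product: 8 [(1R,2R,3R,4R)-1,2,3-trihydroxy-4-(phenylselanyl)cyclohex-5-en-1-yl]methyl benzoate
Conditions: AcOH/H2O/THF (3:1:1), 45 °C
Reagents that add atoms: none
Why: Mild acid hydrolysis of the isopropylidene ketal; aqueous acetic acid should be too weak to activate the C3 hydroxyl towards seleniranium formation or to ionise the allylic C–Se bond, and the primary benzoate is at its thermodynamically preferred position.

Step 8
Reactants: 8 [(1R,2R,3R,4R)-1,2,3-trihydroxy-4-(phenylselanyl)cyclohex-5-en-1-yl]methyl benzoate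
Product: 9 [(1R,2R,3R,4R)-2,3-diacetoxy-1-hydroxy-4-(phenylselanyl)cyclohex-5-en-1-yl]methyl benzoate
Conditions: Ac2O (3 equiv), pyridine, DMAP (5 mol %), CH2Cl2, 0 °C to rt
Reagents that add atoms: acetic anhydride, CC(=O)OC(C)=O
Why: Nucleophile-catalysed acetylation of the two secondary hydroxyls; the tertiary C1 hydroxyl, flanked by C2, C6 and C7, should not be acylated at 0 °C with a limited excess of anhydride.

Step 9
Reactants: 9 [(1R,2R,3R,4R)-2,3-diacetoxy-1-hydroxy-4-(phenylselanyl)cyclohex-5-en-1-yl]methyl benzoate
Product: 12 [(1S,2S,5S,6R)-5,6-diacetoxy-1,2-dihydroxycyclohex-3-en-1-yl]methyl benzoate, via allylic selenoxide 10 (not isolated), via allylic selenenate ester 11 (not isolated)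
Conditions: 30% aq H2O2 (3 equiv), pyridine (3 equiv), CH2Cl2, 0 °C to rt
Reagents that add atoms: hydrogen peroxide, OO
Why: Oxidation at selenium gives selenoxide 10, which undergoes the [2,3]-sigmatropic selenoxide–selenenate rearrangement through a five-membered envelope transition state; the shift is suprafacial, so oxygen is delivered to C6 on the face that carried selenium at C4 (the face of the C1 hydroxyl) and the double bond moves to C4=C5. The Se–O bond of 11 is then cleaved by the aqueous peroxide to free the C6 hydroxyl; the rearrangement should be far faster than selenoxide syn-elimination, which would also have to form an enol acetate towards C3.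

## Compound list

1 | benzoic acid | OC(=O)c1ccccc1 | starting material
2 | (1S,2R)-1,2-dihydroxycyclohexa-3,5-diene-1-carboxylic acid | C1=CC=C[C@@](O)(C(=O)O)[C@@H]1O | intermediate
3 | (3aS,7aR)-2,2-dimethyl-3a,7a-dihydro-1,3-benzodioxole-3a-carboxylic acid | C1=CC=C[C@]2(C(=O)O)OC(C)(C)O[C@H]12 | intermediate
4 | [(3aR,7aR)-2,2-dimethyl-3a,7a-dihydro-1,3-benzodioxol-3a-yl]methanol | C1=CC=C[C@]2(CO)OC(C)(C)O[C@H]12 | intermediate
5 | [(3aR,7aR)-2,2-dimethyl-3a,7a-dihydro-1,3-benzodioxol-3a-yl]methyl benzoate | C1=CC=C[C@]2(COC(=O)c3ccccc3)OC(C)(C)O[C@H]12 | intermediate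
6 | [(1R,2R,3S,4S)-3,4-epoxy-1,2-(isopropylidenedioxy)cyclohex-5-en-1-yl]methyl benzoate | [C@H]12O[C@H]1C=C[C@]3(COC(=O)c4ccccc4)OC(C)(C)O[C@H]23 | intermediate
7 | [(1R,2R,3R,4R)-3-hydroxy-1,2-(isopropylidenedioxy)-4-(phenylselanyl)cyclohex-5-en-1-yl]methyl benzoate | O[C@H]1[C@H]([Se]c2ccccc2)C=C[C@]3(COC(=O)c4ccccc4)OC(C)(C)O[C@H]13 | intermediate
8 | [(1R,2R,3R,4R)-1,2,3-trihydroxy-4-(phenylselanyl)cyclohex-5-en-1-yl]methyl benzoate | O[C@H]1[C@H]([Se]c2ccccc2)C=C[C@@](O)(COC(=O)c3ccccc3)[C@@H]1O | intermediate
9 | [(1R,2R,3R,4R)-2,3-diacetoxy-1-hydroxy-4-(phenylselanyl)cyclohex-5-en-1-yl]methyl benzoate | CC(=O)O[C@H]1[C@H]([Se]c2ccccc2)C=C[C@@](O)(COC(=O)c3ccccc3)[C@@H]1OC(C)=O | intermediate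
10 | [(1R,2R,3R,4R)-2,3-diacetoxy-1-hydroxy-4-(phenylseleninyl)cyclohex-5-en-1-yl]methyl benzoate (both configurations at selenium) | CC(=O)O[C@H]1[C@H]([Se](=O)c2ccccc2)C=C[C@@](O)(COC(=O)c3ccccc3)[C@@H]1OC(C)=O | intermediate
11 | [(1R,2S,5S,6R)-5,6-diacetoxy-1-hydroxy-2-(phenylselanyloxy)cyclohex-3-en-1-yl]methyl benzoate | CC(=O)O[C@H]1C=C[C@H](O[Se]c2ccccc2)[C@@](O)(COC(=O)c3ccccc3)[C@@H]1OC(C)=O | intermediate
12 | [(1S,2S,5S,6R)-5,6-diacetoxy-1,2-dihydroxycyclohex-3-en-1-yl]methyl benzoate | CC(=O)O[C@H]1C=C[C@H](O)[C@@](O)(COC(=O)c2ccccc2)[C@@H]1OC(C)=O | target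

## Step count and least certain steps

Total step count: 9. Longest linear sequence: 9 steps (the route is fully linear from 1).

**Step 1 (key step).**
- What may go wrong: incomplete conversion or onward oxidation if the dehydrogenase block of the strain is leaky, and rearomatisation of the dienediol by acid-promoted loss of water during the acidic extraction and concentration.
- Fallback (sets out from 1, comes back at 2): reductive instead of oxidative dearomatisation, followed by a classical resolution.
  - Birch reduction of 1 (Li, NH3, t-BuOH; NH4Cl) would give cyclohexa-2,5-diene-1-carboxylic acid F1.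
  - Hydroxylation of its dianion (LDA, THF, −78 °C; 2-(phenylsulfonyl)-3-phenyloxaziridine) would give the achiral 1-hydroxycyclohexa-2,5-diene-1-carboxylic acid F2.
  - Hydroxyl-directed epoxidation of one of its two equivalent double bonds (VO(acac)2 cat., t-BuOOH, CH2Cl2) would give racemic cis-2-hydroxy-7-oxabicyclo[4.1.0]hept-3-ene-2-carboxylic acid F3.
  - Base-induced opening of the epoxide towards the allylic CH2 (LiNEt2, THF, 0 °C) would give racemic cis-1,2-dihydroxycyclohexa-3,5-diene-1-carboxylic acid F4.
  - Crystallisation with 1-phenylethylamine of the required handedness would give the 1-phenylethylammonium salt of 2 F5 (the amine would be taken as the enantiomer with which the salt of the wanted acid proves the less soluble). Cold acidification of the salt liberates 2.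

**Step 5.**
- What may go wrong: poor site selectivity between the two double bonds of the diene (the screening of C5=C6 by the C7 substituent is the only bias) and some double epoxidation.
- Fallback (sets out from 5, comes back at 12): oxygenate C3 and C6 together and correct C6 by reduction.
  - Photooxygenation of 5 (O2, tetraphenylporphyrin, visible light, CH2Cl2, −20 °C) should add singlet oxygen across C3/C6 anti to the ketal and give the 3,6-epidioxide of 5 F6.
  - Kornblum–DeLaMare rearrangement (Et3N, CH2Cl2) is expected to remove the bridgehead hydrogen at C6, the one next to the carbon that carries two C–O bonds, and give [3-hydroxy-1,2-(isopropylidenedioxy)-6-oxocyclohex-4-en-1-yl]methyl benzoate F7 with the C3 oxygen already on the correct face.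
  - Ketal hydrolysis (TFA/H2O 9:1, CH2Cl2, 0 °C) would give [(1R,5S,6R)-1,5,6-trihydroxy-2-oxocyclohex-3-en-1-yl]methyl benzoate F8.
  - Acetylation (Ac2O, pyridine) would give [(1R,5S,6R)-5,6-diacetoxy-1-hydroxy-2-oxocyclohex-3-en-1-yl]methyl benzoate F9.
  - Luche reduction (NaBH4, CeCl3·7H2O, MeOH, −78 °C) should deliver hydride axially, anti to the pseudo-axial C1–O bond of the conformer with all large groups equatorial, and give 12.

**Step 7.**
- What may go wrong: loss of the selenium handle under acid, either by activation of the C3 hydroxyl with selenium participation (seleniranium formation and regeneration of the diene) or by ionisation and 1,3-shift of the allylic selenide; a sluggish ketal cleavage would force stronger acid.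
- Fallback (sets out from 7, comes back at 12): rearrange first, so that the acid step acts on a selenium-free compound.
  - Acetylation of 7 (Ac2O, pyridine, DMAP) would give [(1R,2R,3R,4R)-3-acetoxy-1,2-(isopropylidenedioxy)-4-(phenylselanyl)cyclohex-5-en-1-yl]methyl benzoate F10.
  - Oxidation and [2,3]-shift as in step 9 (H2O2, pyridine) would give [3-acetoxy-6-hydroxy-1,2-(isopropylidenedioxy)cyclohex-4-en-1-yl]methyl benzoate F11.
  - The new hydroxyl would be masked ((ClCH2CO)2O, pyridine) as the 6-O-chloroacetate of F11 F12.
  - Ketal hydrolysis (TFA/H2O 9:1, CH2Cl2, 0 °C) would give [5-acetoxy-2-(chloroacetoxy)-1,6-dihydroxycyclohex-3-en-1-yl]methyl benzoate F13.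
  - Acetylation at C2 would give the 6-O-chloroacetyl derivative of 12 F14.
  - Thiourea (2,6-lutidine, MeOH, 40 °C) would remove the chloroacetate selectively and give 12.

**Step 2.**
- What may go wrong: acid-promoted dehydration and rearomatisation of the free dienediol acid before the ketal has formed (the free carboxyl group also opens a decarboxylative pathway).
- Fallback (sets out from 2, comes back at 4): mask the acid under basic conditions first and reduce an ester instead of the acid.
  - MeI and KHCO3 in DMF would give methyl (1S,2R)-1,2-dihydroxycyclohexa-3,5-diene-1-carboxylate F15.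
  - 2,2-Dimethoxypropane and pyridinium p-toluenesulfonate would give methyl (3aS,7aR)-2,2-dimethyl-3a,7a-dihydro-1,3-benzodioxole-3a-carboxylate F16.
  - DIBAL-H (CH2Cl2, −78 to 0 °C) would give 4.

## Further compounds

F1 | step 1 | cyclohexa-2,5-diene-1-carboxylic acid | OC(=O)C1C=CCC=C1
F2 | step 1 | 1-hydroxycyclohexa-2,5-diene-1-carboxylic acid | OC(=O)C1(O)C=CCC=C1
F3 | step 1 | racemic cis-2-hydroxy-7-oxabicyclo[4.1.0]hept-3-ene-2-carboxylic acid (epoxide cis to the hydroxyl, both enantiomers) | OC(=O)[C@]1(O)C=CC[C@H]2O[C@@H]12.OC(=O)[C@@]1(O)C=CC[C@@H]2O[C@H]12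
F4 | step 1 | racemic cis-1,2-dihydroxycyclohexa-3,5-diene-1-carboxylic acid (both enantiomers) | C1=CC=C[C@@](O)(C(=O)O)[C@@H]1O.C1=CC=C[C@](O)(C(=O)O)[C@H]1O
F5 | step 1 | 1-phenylethylammonium (1S,2R)-1,2-dihydroxycyclohexa-3,5-diene-1-carboxylate (the amine, a single enantiomer, is drawn without its configuration) | C1=CC=C[C@@](O)(C(=O)[O-])[C@@H]1O.CC([NH3+])c1ccccc1
F6 | step 5 | [3,6-epidioxy-1,2-(isopropylidenedioxy)cyclohex-4-en-1-yl]methyl benzoate (peroxide bridge anti to the ketal) | C1=C[C@@H]2OO[C@H]1[C@]3(COC(=O)c4ccccc4)OC(C)(C)O[C@H]23
F7 | step 5 | [3-hydroxy-1,2-(isopropylidenedioxy)-6-oxocyclohex-4-en-1-yl]methyl benzoate (C3 hydroxyl anti to the ketal) | O[C@H]1C=CC(=O)[C@]2(COC(=O)c3ccccc3)OC(C)(C)O[C@H]12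
F8 | step 5 | [(1R,5S,6R)-1,5,6-trihydroxy-2-oxocyclohex-3-en-1-yl]methyl benzoate | O[C@H]1C=CC(=O)[C@@](O)(COC(=O)c2ccccc2)[C@@H]1O
F9 | step 5 | [(1R,5S,6R)-5,6-diacetoxy-1-hydroxy-2-oxocyclohex-3-en-1-yl]methyl benzoate | CC(=O)O[C@H]1C=CC(=O)[C@@](O)(COC(=O)c2ccccc2)[C@@H]1OC(C)=O
F10 | step 7 | [(1R,2R,3R,4R)-3-acetoxy-1,2-(isopropylidenedioxy)-4-(phenylselanyl)cyclohex-5-en-1-yl]methyl benzoate | CC(=O)O[C@H]1[C@H]([Se]c2ccccc2)C=C[C@]3(COC(=O)c4ccccc4)OC(C)(C)O[C@H]13
F11 | step 7 | [3-acetoxy-6-hydroxy-1,2-(isopropylidenedioxy)cyclohex-4-en-1-yl]methyl benzoate (configuration as in 12) | CC(=O)O[C@H]1C=C[C@H](O)[C@]2(COC(=O)c3ccccc3)OC(C)(C)O[C@H]12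
F12 | step 7 | [3-acetoxy-6-(chloroacetoxy)-1,2-(isopropylidenedioxy)cyclohex-4-en-1-yl]methyl benzoate (configuration as in 12) | CC(=O)O[C@H]1C=C[C@H](OC(=O)CCl)[C@]2(COC(=O)c3ccccc3)OC(C)(C)O[C@H]12
F13 | step 7 | [5-acetoxy-2-(chloroacetoxy)-1,6-dihydroxycyclohex-3-en-1-yl]methyl benzoate (configuration as in 12) | CC(=O)O[C@H]1C=C[C@H](OC(=O)CCl)[C@@](O)(COC(=O)c2ccccc2)[C@@H]1O
F14 | step 7 | [5,6-diacetoxy-2-(chloroacetoxy)-1-hydroxycyclohex-3-en-1-yl]methyl benzoate (configuration as in 12) | CC(=O)O[C@H]1C=C[C@H](OC(=O)CCl)[C@@](O)(COC(=O)c2ccccc2)[C@@H]1OC(C)=O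
F15 | step 2 | methyl (1S,2R)-1,2-dihydroxycyclohexa-3,5-diene-1-carboxylate | C1=CC=C[C@@](O)(C(=O)OC)[C@@H]1O
F16 | step 2 | methyl (3aS,7aR)-2,2-dimethyl-3a,7a-dihydro-1,3-benzodioxole-3a-carboxylate | C1=CC=C[C@]2(C(=O)OC)OC(C)(C)O[C@H]12
A1 | alternative 1 | [3-acetoxy-6-(tert-butyldimethylsilyloxy)cyclohexa-1,4-dien-1-yl]methyl benzoate (3,6-trans, configuration as in 12) | CC(=O)O[C@H]1C=C[C@H](O[Si](C)(C)C(C)(C)C)C(COC(=O)c2ccccc2)=C1
A2 | alternative 1 | [5-acetoxy-2-(tert-butyldimethylsilyloxy)-1,6-dihydroxycyclohex-3-en-1-yl]methyl benzoate (configuration as in 12) | CC(=O)O[C@H]1C=C[C@H](O[Si](C)(C)C(C)(C)C)[C@@](O)(COC(=O)c2ccccc2)[C@@H]1O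
A3 | alternative 2 | 2-C-(benzoyloxymethyl)-3,4-di-O-acetyl open-chain diene: 4,5-diacetoxy-2,3-dihydroxy-2-vinylhept-6-en-1-yl benzoate (configuration as in 12) | C=C[C@H](O)[C@@](O)(COC(=O)c1ccccc1)[C@H](OC(C)=O)[C@@H](OC(C)=O)C=C
A4 | alternative 3 | racemic 1-oxaspiro[2.5]octa-5,7-dien-4-one (both enantiomers) | O=C1C=CC=C[C@]12CO2.O=C1C=CC=C[C@@]12CO2
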